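Ring D is cut across the D1–D2 and D5–D6 bonds into a four-carbon cyclobutenone (D2–D5, carrying the D4 methoxy and D5 methyl groups) and a two-carbon silyl ynol ether (D1, D6) that already bears the C8–CH2 bridge and the benzyl-protected (+)-catechin core. The feature exploited is the fully substituted, 1,3,5-trioxygenated ring D: one thermal cascade closes this ring and delivers its three oxygens differentiated by connectivity alone (D2 free phenol, D4 methyl ether, D6 silyl ether), leaving only D3 open for acylation ortho to the D2 hydroxyl. The precursor is 8-(3-triisopropylsiloxyprop-2-ynyl)-penta-O-benzylcatechin; C2 and C3 come unchanged from catechin.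

Key step: step 8

Assumption on the chemistry: ring-D locants run D1 (methylene-bearing carbon), D2 (OH), D3 (isobutyryl), D4 (OMe), D5 (Me), D6 (OH); the D3 acyl group is introduced by ortho-formylation, Grignard addition and oxidation, so that no Lewis-acid acyl shift is run in the presence of the benzyl ethers, the silyl ether and the diarylmethane bridge; the volatile ynol ether 3 is handled as a titrated ethereal solution.

Step 1
Reactants: 1 chloroacetaldehyde dimethyl acetal (2-chloro-1,1-dimethoxyethane)
Product: 3 1-methoxyprop-1-yne, via sodium methoxyacetylide 2 (not isolated)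
Conditions: NaNH2 (3.1 equiv), liquid NH3, −33 °C; MeI (1.2 equiv), −33 °C; NH3 evaporated, extraction into Et2O
Reagents that add atoms: methyl iodide CI
Why: Two base-induced eliminations (loss of methanol, then of HCl) and deprotonation by NaNH2 should convert 1 into acetylide 2, and C-alkylation of this alkoxyacetylide with MeI in liquid ammonia (classical acetylide alkylation) installs the future D5 methyl group while a methoxy group of 1 becomes the D4 methyl ether, so that no later O-methylation or ether exchange is needed.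

Step 2
Reactants: 3 1-methoxyprop-1-yne; 4 trichloroacetyl chloride
Product: 6 4,4-dichloro-3-methoxy-2-methylcyclobut-2-en-1-one, via dichloroketene 5 (not isolated)
Conditions: zinc–copper couple, Et2O–DME, slow addition of 4, rt
Reagents that add atoms: none
Why: Zinc dechlorination of 4 generates dichloroketene 5, which undergoes ketene–ynol ether [2+2] cycloaddition with 3; the methyl-bearing alkyne carbon (remote from oxygen, nucleophilic) bonds to the ketene carbonyl carbon, so methyl ends at C2 and methoxy at C3, and DME ties up the ZnCl2 that would otherwise degrade the ynol ether.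

Step 3
Reactants: 6 4,4-dichloro-3-methoxy-2-methylcyclobut-2-en-1-one
Product: 7 3-methoxy-2-methylcyclobut-2-en-1-one
Conditions: Zn dust, AcOH, TMEDA, MeOH, 0 °C to rt
Reagents that add atoms: none
Why: Reductive dehalogenation of the α,α-dichloro ketone by zinc (zinc enolate formation and protonation, twice) under amine-buffered conditions removes both chlorines without opening the strained vinylogous ester, and methanol as solvent makes any alkoxy exchange at C3 degenerate.

Step 4
Reactants: 8 (+)-catechin
Product: 10 penta-O-benzyl-(+)-catechin, via 5,7,3',4'-tetra-O-benzylcatechin 9 (not isolated)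
Conditions: BnBr (6 equiv), K2CO3 (6 equiv), DMF, 0 °C to rt; then NaH (3 equiv), 0 °C to rt, same flask
Reagents that add atoms: benzyl bromide BrCc1ccccc1
Why: Williamson ether synthesis in two stages: the four phenols are benzylated under K2CO3 first, so that when NaH is added for the C3 alcohol no B-ring phenoxide remains that could open ring C through a quinone methide and epimerize C2; the (2R,3S) configuration is carried over unchanged.

Step 5
Reactants: 10 penta-O-benzyl-(+)-catechin
Product: 11 8-bromo-penta-O-benzylcatechin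
Conditions: NBS (1.0 equiv), CH2Cl2, −78 °C to rt
Reagents that add atoms: N-bromosuccinimide O=C1CCC(=O)N1Br
Why: Electrophilic aromatic bromination: C8, flanked by O1 and the C7 benzyloxy group, is the most nucleophilic position of the phloroglucinol-type ring A in benzylated flavan-3-ols, and one equivalent at low temperature should stop before C6 reacts.

Step 6
Reactants: 11 8-bromo-penta-O-benzylcatechin
Product: 12 ethyl 2-(penta-O-benzylcatechin-8-yl)acetate
Conditions: BrZnCH2CO2Et (from ethyl bromoacetate and Zn dust, THF), Pd2(dba)3 (2.5 mol %), XPhos (10 mol %), THF, 65 °C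
Reagents that add atoms: ethyl bromoacetate CCOC(=O)CBr
Why: Negishi-type α-arylation of a zinc ester enolate (Reformatsky reagent): zerovalent palladium carrying the bulky biarylphosphine inserts into the hindered C8–Br bond, transmetalation and reductive elimination form the C8–CH2 bond, and the nearly neutral zinc reagent avoids Claisen condensation, double arylation and attack on the benzyl ethers.

Step 7
Reactants: 12 ethyl 2-(penta-O-benzylcatechin-8-yl)acetate
Product: 15 8-(3-triisopropylsiloxyprop-2-ynyl)-penta-O-benzylcatechin, via lithium dibromoenolate 13 (not isolated), via lithium ynolate 14 (not isolated)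
Conditions: CH2Br2, lithium 2,2,6,6-tetramethylpiperidide, THF, −78 °C; LiN(SiMe3)2, −78 to −20 °C; n-BuLi, −78 to 0 °C; TIPSCl, −78 °C to rt
Reagents that add atoms: dibromomethane BrCBr; chlorotriisopropylsilane CC(C)[Si](Cl)(C(C)C)C(C)C
Why: Kowalski ester homologation intercepted at the ynolate: (dibromomethyl)lithium adds to the ester carbonyl at −78 °C faster than it enolizes the ester, collapse and deprotonation give enolate 13, bromine–lithium exchange produces a carbenoid whose 1,2-shift of the flavanylmethyl group (Fritsch–Buttenberg–Wiechell type) with loss of LiBr gives ynolate 14, and the bulky TIPSCl silylates 14 on oxygen; the ester carbonyl carbon becomes D6 and the carbon from CH2Br2 becomes D1.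

Step 8
Reactants: 15 8-(3-triisopropylsiloxyprop-2-ynyl)-penta-O-benzylcatechin; 7 3-methoxy-2-methylcyclobut-2-en-1-one
Product: 20 2-[(penta-O-benzylcatechin-8-yl)methyl]-5-methoxy-4-methyl-3-(triisopropylsiloxy)phenol, via vinylketene 16 (not isolated), via vinylcyclobutenone 17 (not isolated), via dienylketene 18 (not isolated), via cyclohexadienone 19 (not isolated)
Conditions: 7 (1.3 equiv, two portions), toluene, 80 °C then 110 °C, argon
Reagents that add atoms: none
Why: Thermal 4-electron electrocyclic opening of 7 gives methoxyvinylketene 16, whose [2+2] cycloaddition with the ynol ether of 15 forms D1–D2 (ketene carbonyl carbon to the CH2-bearing alkyne carbon) and D5–D6 (methyl-bearing ketene carbon to the siloxy carbon) in vinylcyclobutenone 17. Reversible 4-electron opening of 17 gives dienylketene 18, and ring D is closed by 6-electron disrotatory electrocyclization of 18 between the ketene carbon (D2) and the terminal CH2 (D3) to dienone 19, which tautomerizes to phenol 20. The closest known reaction is the Danheiser benzannulation of cyclobutenones with trialkylsiloxyalkynes, which gives mono-silylated resorcinols. No lasting stereocentre is created: the quaternary carbon of 17 forms without control and is erased on ring opening, and C2 and C3 are spectators under neutral thermal conditions. The only selectivity required is the orientation of the ketene–alkyne cycloaddition, secured by the polarization of the siloxyalkyne (the carbon remote from oxygen is the nucleophile), which by connectivity places the ketene oxygen at D2 as free hydroxyl, the siloxy group at D6, methoxy at D4, methyl at D5 and hydrogen at D3. Portionwise addition of the inexpensive partner 7 keeps the ketene concentration low, disfavouring ketene oligomerization and acylation of the new phenol.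

Step 9
Reactants: 20 2-[(penta-O-benzylcatechin-8-yl)methyl]-5-methoxy-4-methyl-3-(triisopropylsiloxy)phenol
Product: 21 2-hydroxy-6-methoxy-5-methyl-3-[(penta-O-benzylcatechin-8-yl)methyl]-4-(triisopropylsiloxy)benzaldehyde
Conditions: MgCl2 (3 equiv), Et3N (6 equiv), (CH2O)n (8 equiv), THF, 65 °C
Reagents that add atoms: paraformaldehyde (as formaldehyde) C=O
Why: Magnesium-mediated ortho-formylation of a phenol (Casnati–Skattebøl reaction): the magnesium phenoxide of the D2 hydroxyl delivers formaldehyde to its only free ortho carbon, D3, and hydride transfer from the resulting magnesium benzyl alkoxide to a second formaldehyde gives the aldehyde; rings A and B have no free phenol and cannot react, and the non-acidic medium spares benzyl ethers, silyl ether, CH2 bridge and C2, which an acid-mediated acyl shift would put at risk.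

Step 10
Reactants: 21 2-hydroxy-6-methoxy-5-methyl-3-[(penta-O-benzylcatechin-8-yl)methyl]-4-(triisopropylsiloxy)benzaldehyde
Product: 22 1-[2-hydroxy-6-methoxy-5-methyl-3-[(penta-O-benzylcatechin-8-yl)methyl]-4-(triisopropylsiloxy)phenyl]-2-methylpropan-1-ol (epimer mixture at the carbinol carbon)
Conditions: i-PrMgCl (3 equiv), THF, −40 to 0 °C; aq NH4Cl
Reagents that add atoms: isopropylmagnesium chloride CC(C)[Mg]Cl
Why: Grignard addition to an aldehyde: the first equivalent deprotonates the D2 hydroxyl and the chelated salicylaldehyde then accepts the isopropyl group; the new carbinol stereocentre is formed without control and is left as an epimer mixture because step 11 destroys it.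

Step 11
Reactants: 22 1-[2-hydroxy-6-methoxy-5-methyl-3-[(penta-O-benzylcatechin-8-yl)methyl]-4-(triisopropylsiloxy)phenyl]-2-methylpropan-1-ol
Product: 23 1-[2-hydroxy-6-methoxy-5-methyl-3-[(penta-O-benzylcatechin-8-yl)methyl]-4-(triisopropylsiloxy)phenyl]-2-methylpropan-1-one
Conditions: MnO2 (activated, excess), CH2Cl2, rt
Reagents that add atoms: none
Why: Oxidation of a benzylic alcohol with activated MnO2, selective for the electron-rich benzylic carbinol over the benzyl ethers and the diarylmethane CH2; both epimers of 22 converge on one ketone, stabilized by its hydrogen bond to the D2 hydroxyl.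

Step 12
Reactants: 23 1-[2-hydroxy-6-methoxy-5-methyl-3-[(penta-O-benzylcatechin-8-yl)methyl]-4-(triisopropylsiloxy)phenyl]-2-methylpropan-1-one
Product: 24 8-[(2,6-dihydroxy-3-isobutyryl-4-methoxy-5-methylphenyl)methyl]-penta-O-benzylcatechin
Conditions: Bu4NF (1.2 equiv), AcOH (1.2 equiv), THF, 0 °C
Reagents that add atoms: none
Why: Fluoride-induced cleavage of an aryl silyl ether (strong Si–F bond, phenoxide leaving group); the AcOH buffer protonates the released D6 phenoxide at once, which protects the air-sensitive acylphloroglucinol ring and leaves benzyl ethers and ketone alone.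

Step 13
Reactants: 24 8-[(2,6-dihydroxy-3-isobutyryl-4-methoxy-5-methylphenyl)methyl]-penta-O-benzylcatechin
Product: 25 pilosanol B
Conditions: H2 (1 atm), Pd/C (10 wt % palladium on carbon), EtOAc–MeOH, rt
Reagents that add atoms: none
Why: Hydrogenolysis of the four aryl benzyl ethers and the C3 alkyl benzyl ether over palladium at atmospheric pressure; the hydrogen-bonded, flanked aryl ketone, the diarylmethane bridge and the C2–O1 bond are expected to survive these mild neutral conditions, so C2 and C3 keep the catechin configuration.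

Compound list
1 | chloroacetaldehyde dimethyl acetal (2-chloro-1,1-dimethoxyethane) | COC(CCl)OC | starting material
2 | sodium methoxyacetylide | [Na+].[C-]#COC | intermediate
3 | 1-methoxyprop-1-yne | CC#COC | intermediate
4 | trichloroacetyl chloride | ClC(=O)C(Cl)(Cl)Cl | starting material
5 | dichloroketene | ClC(Cl)=C=O | intermediate
6 | 4,4-dichloro-3-methoxy-2-methylcyclobut-2-en-1-one | COC1=C(C)C(=O)C1(Cl)Cl | intermediate
7 | 3-methoxy-2-methylcyclobut-2-en-1-one | COC1=C(C)C(=O)C1 | intermediate
8 | (+)-catechin, (2R,3S) | O[C@H]1Cc2c(O)cc(O)cc2O[C@@H]1c1ccc(O)c(O)c1 | starting material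
9 | 5,7,3',4'-tetra-O-benzylcatechin, (2R,3S), C3 hydroxyl free | c1c(OCc2ccccc2)cc(OCc2ccccc2)c2c1O[C@H](c1ccc(OCc3ccccc3)c(OCc3ccccc3)c1)[C@@H](O)C2 | intermediate
10 | penta-O-benzyl-(+)-catechin, (2R,3S)-3,5,7-tris(benzyloxy)-2-[3,4-bis(benzyloxy)phenyl]chroman | c1c(OCc2ccccc2)cc(OCc2ccccc2)c2c1O[C@H](c1ccc(OCc3ccccc3)c(OCc3ccccc3)c1)[C@@H](OCc1ccccc1)C2 | intermediate
11 | 8-bromo-penta-O-benzylcatechin, (2R,3S) | Brc1c(OCc2ccccc2)cc(OCc2ccccc2)c2c1O[C@H](c1ccc(OCc3ccccc3)c(OCc3ccccc3)c1)[C@@H](OCc1ccccc1)C2 | intermediate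
12 | ethyl 2-(penta-O-benzylcatechin-8-yl)acetate, (2R,3S) | CCOC(=O)Cc1c(OCc2ccccc2)cc(OCc2ccccc2)c2c1O[C@H](c1ccc(OCc3ccccc3)c(OCc3ccccc3)c1)[C@@H](OCc1ccccc1)C2 | intermediate
13 | lithium enolate of 1,1-dibromo-3-(penta-O-benzylcatechin-8-yl)propan-2-one | [Li+].[O-]C(=C(Br)Br)Cc1c(OCc2ccccc2)cc(OCc2ccccc2)c2c1O[C@H](c1ccc(OCc3ccccc3)c(OCc3ccccc3)c1)[C@@H](OCc1ccccc1)C2 | intermediate
14 | lithium 3-(penta-O-benzylcatechin-8-yl)prop-1-yn-1-olate (ynolate) | [Li+].[O-]C#CCc1c(OCc2ccccc2)cc(OCc2ccccc2)c2c1O[C@H](c1ccc(OCc3ccccc3)c(OCc3ccccc3)c1)[C@@H](OCc1ccccc1)C2 | intermediate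
15 | 8-(3-triisopropylsiloxyprop-2-ynyl)-penta-O-benzylcatechin, (2R,3S) | CC(C)[Si](C(C)C)(C(C)C)OC#CCc1c(OCc2ccccc2)cc(OCc2ccccc2)c2c1O[C@H](c1ccc(OCc3ccccc3)c(OCc3ccccc3)c1)[C@@H](OCc1ccccc1)C2 | intermediate
16 | 3-methoxy-2-methylbuta-1,3-dien-1-one (methoxyvinylketene) | COC(=C)C(C)=C=O | intermediate
17 | 4-(1-methoxyvinyl)-4-methyl-2-[(penta-O-benzylcatechin-8-yl)methyl]-3-(triisopropylsiloxy)cyclobut-2-en-1-one, quaternary ring carbon unassigned | COC(=C)C1(C)C(=O)C(Cc2c(OCc3ccccc3)cc(OCc3ccccc3)c3c2O[C@H](c2ccc(OCc4ccccc4)c(OCc4ccccc4)c2)[C@@H](OCc2ccccc2)C3)=C1O[Si](C(C)C)(C(C)C)C(C)C | intermediate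
18 | dienylketene, 5-methoxy-4-methyl-2-[(penta-O-benzylcatechin-8-yl)methyl]-3-(triisopropylsiloxy)hexa-1,3,5-trien-1-one, methoxyvinyl group cis to the ketene carbon | C=C(OC)/C(C)=C(O[Si](C(C)C)(C(C)C)C(C)C)\C(Cc1c(OCc2ccccc2)cc(OCc2ccccc2)c2c1O[C@H](c1ccc(OCc3ccccc3)c(OCc3ccccc3)c1)[C@@H](OCc1ccccc1)C2)=C=O | intermediate
19 | 5-methoxy-4-methyl-2-[(penta-O-benzylcatechin-8-yl)methyl]-3-(triisopropylsiloxy)cyclohexa-2,4-dien-1-one | COC1=C(C)C(O[Si](C(C)C)(C(C)C)C(C)C)=C(Cc2c(OCc3ccccc3)cc(OCc3ccccc3)c3c2O[C@H](c2ccc(OCc4ccccc4)c(OCc4ccccc4)c2)[C@@H](OCc2ccccc2)C3)C(=O)C1 | intermediate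
20 | 2-[(penta-O-benzylcatechin-8-yl)methyl]-5-methoxy-4-methyl-3-(triisopropylsiloxy)phenol (D2 OH free, D6 silyl ether, D3 H) | COc1cc(O)c(Cc2c(OCc3ccccc3)cc(OCc3ccccc3)c3c2O[C@H](c2ccc(OCc4ccccc4)c(OCc4ccccc4)c2)[C@@H](OCc2ccccc2)C3)c(O[Si](C(C)C)(C(C)C)C(C)C)c1C | intermediate
21 | 2-hydroxy-6-methoxy-5-methyl-3-[(penta-O-benzylcatechin-8-yl)methyl]-4-(triisopropylsiloxy)benzaldehyde (D3 formyl) | COc1c(C=O)c(O)c(Cc2c(OCc3ccccc3)cc(OCc3ccccc3)c3c2O[C@H](c2ccc(OCc4ccccc4)c(OCc4ccccc4)c2)[C@@H](OCc2ccccc2)C3)c(O[Si](C(C)C)(C(C)C)C(C)C)c1C | intermediate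
22 | D3 carbinol, 1-aryl-2-methylpropan-1-ol, carbinol carbon as epimer mixture | COc1c(C(O)C(C)C)c(O)c(Cc2c(OCc3ccccc3)cc(OCc3ccccc3)c3c2O[C@H](c2ccc(OCc4ccccc4)c(OCc4ccccc4)c2)[C@@H](OCc2ccccc2)C3)c(O[Si](C(C)C)(C(C)C)C(C)C)c1C | intermediate
23 | D3 isobutyryl ketone with D6 triisopropylsilyl ether, penta-O-benzyl | COc1c(C(=O)C(C)C)c(O)c(Cc2c(OCc3ccccc3)cc(OCc3ccccc3)c3c2O[C@H](c2ccc(OCc4ccccc4)c(OCc4ccccc4)c2)[C@@H](OCc2ccccc2)C3)c(O[Si](C(C)C)(C(C)C)C(C)C)c1C | intermediate
24 | penta-O-benzylpilosanol B, 8-[(2,6-dihydroxy-3-isobutyryl-4-methoxy-5-methylphenyl)methyl]-penta-O-benzylcatechin | COc1c(C(=O)C(C)C)c(O)c(Cc2c(OCc3ccccc3)cc(OCc3ccccc3)c3c2O[C@H](c2ccc(OCc4ccccc4)c(OCc4ccccc4)c2)[C@@H](OCc2ccccc2)C3)c(O)c1C | intermediate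
25 | pilosanol B, (2R,3S) | COc1c(C)c(O)c(Cc2c(O)cc(O)c3c2O[C@H](c2ccc(O)c(O)c2)[C@@H](O)C3)c(O)c1C(=O)C(C)C | target

Total step count: 13. Longest linear sequence: 10 steps (steps 4 to 13, from (+)-catechin 8 to 25); the cyclobutenone branch (steps 1 to 3) joins at step 8.

Steps most likely to fail

Step 8. Capture of vinylketene 16 by the congested, flavan-bearing siloxyalkyne may be outrun by ketene oligomerization, and long heating may isomerize the siloxyalkyne to a silylketene before 7 has opened. The fallback sets out from 15 and returns at 20; it generates 16 at room temperature by a photochemical Wolff rearrangement instead of thermal ring opening. Methoxyethene is lithiated with t-BuLi (THF, −78 to 0 °C) to give 1-methoxyvinyllithium F1, and F1 is acylated with commercial N-methoxy-N-methylpropanamide to give 2-methoxypent-1-en-3-one F2. Trifluoroacetylation of F2 (LiN(SiMe3)2, THF, −78 °C; 2,2,2-trifluoroethyl trifluoroacetate) should give 1,1,1-trifluoro-5-methoxy-3-methylhex-5-ene-2,4-dione F3, and detrifluoroacetylative diazo transfer to F3 (MsN3, Et3N, H2O, MeCN) should give 2-diazo-4-methoxypent-4-en-3-one F4. Irradiation of F4 (300 nm, CH2Cl2, rt) in the presence of 15 expels nitrogen, the methoxyvinyl group migrates, and the resulting 16 is intercepted by 15; brief warming of the photolysate (80 °C) should complete the passage through 17, 18 and 19 to 20.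

Step 7. The carbenoid base may enolize the arylacetate instead of adding to its carbonyl group, and excess alkyllithium may metalate C6–H or a benzylic ether position while the carbenoid rearranges. The fallback sets out from 12 and returns at 15; it reaches the ynolate by oxidation of an acetylide. Reduction of 12 with i-Bu2AlH (CH2Cl2, −78 °C) gives 2-(penta-O-benzylcatechin-8-yl)acetaldehyde F5. Ohira–Bestmann homologation of F5 (dimethyl (1-diazo-2-oxopropyl)phosphonate, K2CO3, MeOH, 0 °C) gives 8-(prop-2-ynyl)-penta-O-benzylcatechin F6. Deprotonation of F6 with LiN(SiMe3)2 (THF, −78 °C) gives the lithium acetylide of 8-(prop-2-ynyl)-penta-O-benzylcatechin F7, and F7 is oxidized by t-BuOOLi (−78 to 0 °C) to ynolate 14, which is silylated with TIPSOTf to 15.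

Step 6. Oxidative addition of zerovalent palladium into the di-ortho-oxygenated, electron-rich C8–Br bond may be slow, so that protodebromination and decay of the zinc enolate take over. The fallback sets out from 11 and returns at 12; it makes the C8–C bond by polar addition. Bromine–lithium exchange on 11 (n-BuLi, THF, −78 °C) gives 8-lithio-penta-O-benzylcatechin F8. Addition of F8 to freshly cracked ethyl glyoxylate and quenching of the alkoxide with Ac2O gives ethyl 2-acetoxy-2-(penta-O-benzylcatechin-8-yl)acetate F9, as an epimer mixture at the new carbon. Treatment of F9 with SmI2 (THF–MeOH, −78 °C) then removes the α-acetoxy group reductively to give 12.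

Further compounds
F1 | step 8 | 1-methoxyvinyllithium | [Li]C(=C)OC
F2 | step 8 | 2-methoxypent-1-en-3-one | C=C(OC)C(=O)CC
F3 | step 8 | 1,1,1-trifluoro-5-methoxy-3-methylhex-5-ene-2,4-dione | C=C(OC)C(=O)C(C)C(=O)C(F)(F)F
F4 | step 8 | 2-diazo-4-methoxypent-4-en-3-one | C=C(OC)C(=O)C(C)=[N+]=[N-]
F5 | step 7 | 2-(penta-O-benzylcatechin-8-yl)acetaldehyde | O=CCc1c(OCc2ccccc2)cc(OCc2ccccc2)c2c1O[C@H](c1ccc(OCc3ccccc3)c(OCc3ccccc3)c1)[C@@H](OCc1ccccc1)C2
F6 | step 7 | 8-(prop-2-ynyl)-penta-O-benzylcatechin | C#CCc1c(OCc2ccccc2)cc(OCc2ccccc2)c2c1O[C@H](c1ccc(OCc3ccccc3)c(OCc3ccccc3)c1)[C@@H](OCc1ccccc1)C2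
F7 | step 7 | lithium acetylide of 8-(prop-2-ynyl)-penta-O-benzylcatechin | [Li]C#CCc1c(OCc2ccccc2)cc(OCc2ccccc2)c2c1O[C@H](c1ccc(OCc3ccccc3)c(OCc3ccccc3)c1)[C@@H](OCc1ccccc1)C2
F8 | step 6 | 8-lithio-penta-O-benzylcatechin | [Li]c1c(OCc2ccccc2)cc(OCc2ccccc2)c2c1O[C@H](c1ccc(OCc3ccccc3)c(OCc3ccccc3)c1)[C@@H](OCc1ccccc1)C2
F9 | step 6 | ethyl 2-acetoxy-2-(penta-O-benzylcatechin-8-yl)acetate | CCOC(=O)C(OC(C)=O)c1c(OCc2ccccc2)cc(OCc2ccccc2)c2c1O[C@H](c1ccc(OCc3ccccc3)c(OCc3ccccc3)c1)[C@@H](OCc1ccccc1)C2
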